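## Retrosynthetic overview

1. The target is a (2S,4S)-2,4-cis-4-arylflavan. Disconnect C4–H: hydride is delivered last to a planar C4 benzylic cation, steered by the C2 aryl group, which leads back to a tertiary 4-aryl-flavan-4-ol.
2. Disconnect the C4–C(aryl) bond of that carbinol: the C4 ketyl radical of a (2S)-flavanone plus the phenoxyl radical of 2-dodecanoylphloroglucinol, generated together and joined under visible-light photocatalysis.
3. The flavanone is natural (2S)-liquiritigenin (the only source of chirality), masked as its diacetate. The acylphloroglucinol comes from phloroglucinol and dodecanenitrile (Hoesch).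
4. Ring order: no ring is built. Rings A and C and the 4-hydroxyphenyl ring arrive in liquiritigenin, the phloroglucinol ring is bought, and the two halves are merged at C4.

Assumption: commercial natural (2S)-(−)-liquiritigenin is used as the single enantiomer (ee confirmed by chiral HPLC before use).

## Route

Step 1
Reactants: 1 phloroglucinol (benzene-1,3,5-triol, anhydrous); 2 dodecanenitrile
Product: 4 1-(2,4,6-trihydroxyphenyl)dodecan-1-one (2-dodecanoylphloroglucinol), via ketiminium chloride 3 (not isolated)
Conditions: ZnCl2 (0.2 equiv), dry HCl gas, Et2O, 0 → 5 °C, 16 h; then H2O, 100 °C, 1 h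
Reagents that add atoms: water, O
Why: Hoesch acylation: the HCl-activated nitrile C-acylates the very nucleophilic phloroglucinol once (the ketiminium salt 3 deactivates the ring toward a second acylation), and hot water hydrolyses 3 to the aryl ketone; no stereocentre is involved.

Step 2
Reactants: 5 (2S)-liquiritigenin, (2S)-7-hydroxy-2-(4-hydroxyphenyl)chroman-4-one
Product: 6 (2S)-7-acetoxy-2-(4-acetoxyphenyl)chroman-4-one (liquiritigenin diacetate)
Conditions: Ac2O (3 equiv), pyridine (4 equiv), CH2Cl2, 0 → 20 °C, 2 h (no DMAP)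
Reagents that add atoms: acetic anhydride, CC(=O)OC(C)=O
Why: Standard O-acetylation of both phenols under weak base, which avoids the retro-oxa-Michael ring opening that would racemise C2; it leaves 4 as the only O–H donor in step 3, and the 4'-acetoxy group later holds back acid ionisation of the C2–O1 bond.

Step 3
Reactants: 4 1-(2,4,6-trihydroxyphenyl)dodecan-1-one; 6 (2S)-7-acetoxy-2-(4-acetoxyphenyl)chroman-4-one
Product: 9 tertiary carbinol 1-{3-[(2S)-7-acetoxy-2-(4-acetoxyphenyl)-4-hydroxychroman-4-yl]-2,4,6-trihydroxyphenyl}dodecan-1-one (C4 epimer mixture), via phenoxyl–ketyl radical pair 7 (not isolated), via dienone tautomer 8 (not isolated)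
Conditions: 4 (3 equiv, the excess recovered unchanged on chromatography), 6 (1 equiv), [Ir(dF(CF3)ppy)2(dtbbpy)]PF6 (2 mol%; dF(CF3)ppy = cyclometalated 2-(2,4-difluorophenyl)-5-(trifluoromethyl)pyridine, dtbbpy = 4,4'-di-tert-butyl-2,2'-bipyridine), Bu4N[O2P(OPh)2] (20 mol%), (PhO)2P(O)OH (20 mol%), degassed MeCN (0.05 M), 450 nm LEDs, 15 °C, 24 h, Ar; filtration through Et3N-deactivated silica
Reagents that add atoms: none
Why: Proposed new method: a redox-neutral photocatalytic ketyl–phenoxyl radical cross-coupling (net C-hydroxyalkylation of a phenol by an unactivated aryl ketone, an addition in which every atom of both partners ends in the product); the excited trivalent iridium complex together with the phosphate base removes H• from the para O–H of 4 by concerted proton-coupled electron transfer, and the divalent iridium so formed together with (PhO)2P(O)OH hydrogen-bonded to the C4 carbonyl of 6 passes that electron and proton on to the ketone, so the net event is the transfer of one hydrogen atom from 4 to 6 that gives radical pair 7 (the O-centred phenoxyl radical of 4 beside the C4 ketyl radical of 6); the nucleophilic, short-lived ketyl then couples at carbon with the electrophilic, longer-lived phenoxyl radical (polarity match and persistent-radical effect; the two free ring CH positions of 4 are equivalent) to give dienone 8, which enolises to 9, while O–C coupling (a hemiketal) and back hydrogen transfer only return 4 and 6; the photon energy of this catalyst (about 60 kcal/mol) roughly balances the gap between the phenol O–H and ketyl O–H bond strengths and the strongly exergonic C–C coupling drives turnover; 4 and 6 do not absorb at 450 nm, so the flavanone is never excited (no photochemical ring opening) and C2 is untouched, and the new C4 centre forms as an epimer mixture that is erased in step 4; the closest known reactions are photocatalytic proton-coupled ketyl generation for ketyl–olefin coupling, photoredox ketyl radical–radical cross-couplings, and the UV photoreaction of benzophenone with hindered phenols that joins ketyl and phenoxyl radicals at carbon.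

Step 4
Reactants: 9 tertiary carbinol 1-{3-[(2S)-7-acetoxy-2-(4-acetoxyphenyl)-4-hydroxychroman-4-yl]-2,4,6-trihydroxyphenyl}dodecan-1-one
Product: 12 target 1-{2,4,6-trihydroxy-3-[(2S,4S)-7-hydroxy-2-(4-hydroxyphenyl)chroman-4-yl]phenyl}dodecan-1-one, via carbenium trifluoroacetate 10 (not isolated), via cis diacetate 11 (not isolated)
Conditions: Et3SiH (2 equiv), TFA (5 equiv), CH2Cl2, −40 → −10 °C, 1 h; evaporate (PhMe azeotrope); then K2CO3 (0.3 equiv), degassed MeOH, 0 → 20 °C, Ar; aq NH4Cl
Reagents that add atoms: none
Why: Ionic hydrogenation then ester methanolysis: TFA ionises the tertiary bis-benzylic carbinol to the planar cation 10, and with ring C in a sofa conformation that keeps the C2 aryl equatorial, Et3SiH attacks C4 axially on the face of H-2 (chair-like, staggered transition state, the same sense as hydride reduction of flavanones to 2,4-cis-flavan-4-ols), so H-4 ends cis to H-2 and the C4 aryl equatorial and cis to the C2 aryl, which is (4S), set by C2 alone; the low temperature and the acetates spare the chelated acyl ketone and the C2–O1 bond, and catalytic base in MeOH then removes both acetates from 11.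

## Compound list

1 | phloroglucinol (benzene-1,3,5-triol) | Oc1cc(O)cc(O)c1 | starting material
2 | dodecanenitrile | CCCCCCCCCCCC#N | starting material
3 | 1-(2,4,6-trihydroxyphenyl)dodecan-1-iminium chloride (ketiminium chloride) | CCCCCCCCCCCC(=[NH2+])c1c(O)cc(O)cc1O.[Cl-] | intermediate (not isolated)
4 | 1-(2,4,6-trihydroxyphenyl)dodecan-1-one | CCCCCCCCCCCC(=O)c1c(O)cc(O)cc1O | intermediate
5 | (2S)-liquiritigenin, (2S)-7-hydroxy-2-(4-hydroxyphenyl)chroman-4-one | O=C1C[C@@H](c2ccc(O)cc2)Oc2cc(O)ccc12 | starting material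
6 | (2S)-7-acetoxy-2-(4-acetoxyphenyl)chroman-4-one | O=C1C[C@@H](c2ccc(OC(C)=O)cc2)Oc2cc(OC(C)=O)ccc12 | intermediate
7 | phenoxyl–ketyl radical pair: 4-dodecanoyl-3,5-dihydroxyphenoxyl radical (O-centred radical of 4) beside (2S)-7-acetoxy-2-(4-acetoxyphenyl)-4-hydroxychroman-4-yl radical (ketyl radical of 6) | CCCCCCCCCCCC(=O)c1c(O)cc([O])cc1O.O[C]1C[C@@H](c2ccc(OC(C)=O)cc2)Oc2cc(OC(C)=O)ccc12 | intermediate (not isolated)
8 | 6-[(2S)-7-acetoxy-2-(4-acetoxyphenyl)-4-hydroxychroman-4-yl]-4-dodecanoyl-3,5-dihydroxycyclohexa-2,4-dien-1-one (dienone tautomer of 9) | CCCCCCCCCCCC(=O)C1=C(O)C(C(=O)C=C1O)C1(O)C[C@@H](c2ccc(OC(C)=O)cc2)Oc2cc(OC(C)=O)ccc12 | intermediate (not isolated)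
9 | 1-{3-[(2S)-7-acetoxy-2-(4-acetoxyphenyl)-4-hydroxychroman-4-yl]-2,4,6-trihydroxyphenyl}dodecan-1-one (C4 epimer mixture) | CCCCCCCCCCCC(=O)c1c(O)cc(O)c(c1O)C1(O)C[C@@H](c2ccc(OC(C)=O)cc2)Oc2cc(OC(C)=O)ccc12 | intermediate
10 | (2S)-7-acetoxy-2-(4-acetoxyphenyl)-4-(3-dodecanoyl-2,4,6-trihydroxyphenyl)chroman-4-ylium trifluoroacetate | CCCCCCCCCCCC(=O)c1c(O)cc(O)c(c1O)[C+]1C[C@@H](c2ccc(OC(C)=O)cc2)Oc2cc(OC(C)=O)ccc12.[O-]C(=O)C(F)(F)F | intermediate (not isolated)
11 | 1-{3-[(2S,4S)-7-acetoxy-2-(4-acetoxyphenyl)chroman-4-yl]-2,4,6-trihydroxyphenyl}dodecan-1-one (2,4-cis) | CCCCCCCCCCCC(=O)c1c(O)cc(O)c([C@H]2C[C@@H](c3ccc(OC(C)=O)cc3)Oc3cc(OC(C)=O)ccc32)c1O | intermediate (not isolated)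
12 | 1-{2,4,6-trihydroxy-3-[(2S,4S)-7-hydroxy-2-(4-hydroxyphenyl)chroman-4-yl]phenyl}dodecan-1-one (2,4-cis) | CCCCCCCCCCCC(=O)c1c(O)cc(O)c([C@H]2C[C@@H](c3ccc(O)cc3)Oc3cc(O)ccc32)c1O | target

## Step count and risks

Total step count: 4. Longest linear sequence: 3 steps (5 → 6 → 9 → 12); compound 4 is made in one step on a side branch.

The three steps most likely to fail, in order:

**Step 3 (proposed new coupling).** Possible failures are pinacol dimerisation of the ketyl radical, net transfer hydrogenation of 6, oxidative dimerisation of 4, or a second coupling on the product. The fallback uses known chemistry, sets out from 6 and returns to the route at 9. NaBH4 in THF/EtOH at −20 °C reduces the ketone of 6 on the face of H-2 to (2S,4S)-7-acetoxy-2-(4-acetoxyphenyl)chroman-4-ol F1. BF3·OEt2 (0.3 equiv) in dioxane/CH2Cl2 at 0 °C ionises F1, and the secondary C4 cation benzylates 4 (3 equiv) in a Friedel–Crafts reaction. This gives 1-{3-[(2S)-7-acetoxy-2-(4-acetoxyphenyl)chroman-4-yl]-2,4,6-trihydroxyphenyl}dodecan-1-one F2 as a C4-epimer mixture, in which the unwanted 2,4-trans isomer is expected to dominate because the arene enters on the face that hydride uses in step 4. DDQ (1.1 equiv) in wet dioxane at 10 °C dehydrogenates the hydroxyaryl–CH unit of both epimers to the ortho-quinone methide 4-dodecanoyl-6-[(2S)-7-acetoxy-2-(4-acetoxyphenyl)chroman-4-ylidene]-3,5-dihydroxycyclohexa-2,4-dien-1-one F3. F3 adds water to give carbinol 9, so step 4 again delivers hydrogen last and corrects C4.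

**Step 4 (facial selectivity of hydride delivery; possible over-reduction of the acyl ketone or of the C2–O1 bond).** The fallback sets out from 9 and returns at 11. Catalytic TsOH·H2O in PhMe at 20 °C dehydrates 9 (E1) to 1-{3-[(2S)-7-acetoxy-2-(4-acetoxyphenyl)-2H-chromen-4-yl]-2,4,6-trihydroxyphenyl}dodecan-1-one F4. H2 (1 atm) over 5% Pd/C in EtOAc at 20 °C in the dark adds both hydrogens to the alkene face opposite the C2 aryl, giving cis diacetate 11. Compound 11 is then methanolysed as in the second stage of step 4.

**Step 1 (the lipophilic ketiminium salt may oil out and hydrolyse incompletely).** The fallback sets out from 1 and returns at 4. Direct Friedel–Crafts C-acylation of 1 with dodecanoyl chloride (1.0 equiv) and AlCl3 (3 equiv) in PhNO2 at 60 °C, followed by aqueous HCl work-up, gives 4 through an acylium ion with no iminium stage. It makes no new compound.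

## Further compounds

F0 | step 1 | none | none
F1 | step 3 | (2S,4S)-7-acetoxy-2-(4-acetoxyphenyl)chroman-4-ol (2,4-cis) | O[C@H]1C[C@@H](c2ccc(OC(C)=O)cc2)Oc2cc(OC(C)=O)ccc21
F2 | step 3 | 1-{3-[(2S)-7-acetoxy-2-(4-acetoxyphenyl)chroman-4-yl]-2,4,6-trihydroxyphenyl}dodecan-1-one (C4 epimer mixture) | CCCCCCCCCCCC(=O)c1c(O)cc(O)c(c1O)C1C[C@@H](c2ccc(OC(C)=O)cc2)Oc2cc(OC(C)=O)ccc12
F3 | step 3 | 4-dodecanoyl-6-[(2S)-7-acetoxy-2-(4-acetoxyphenyl)chroman-4-ylidene]-3,5-dihydroxycyclohexa-2,4-dien-1-one (ortho-quinone methide) | CCCCCCCCCCCC(=O)C1=C(O)C(C(=O)C=C1O)=C1C[C@@H](c2ccc(OC(C)=O)cc2)Oc2cc(OC(C)=O)ccc12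
F4 | step 4 | 1-{3-[(2S)-7-acetoxy-2-(4-acetoxyphenyl)-2H-chromen-4-yl]-2,4,6-trihydroxyphenyl}dodecan-1-one | CCCCCCCCCCCC(=O)c1c(O)cc(O)c(c1O)C1=C[C@@H](c2ccc(OC(C)=O)cc2)Oc2cc(OC(C)=O)ccc12
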